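**Strategy**

Tetralin numbering is used: C1 carries the pendant aryl, C4 is the benzylic CH2, ring A is the fused benzene ring, ring B the saturated ring. Ring B is disconnected at C4–C4a and C2–C3, so that C4, C3 and the C3 hydroxymethyl carbon come from buta-1,3-diene. One palladium-catalysed operation with a chiral ligand joins the C4a bromide of ring A to a diene terminus and closes ring B by attack of C2 on the allyl unit, setting C3. It exploits that C4a is ortho to C8a and that C2 lies between C1 and its hydroxymethyl carbon: held as ketone and ester, they make C2 a soft nucleophile. The precursor is an open-chain ortho-bromoaroylacetate.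

Key step: step 3

Remark: the target is read as the (1R,2R,3R) isomer (aryl and C2 hydroxymethyl cis, the two hydroxymethyl groups trans); in step 3 the ligand antipode that furnishes (2S,3S)-6 is taken.

**Route**

Step 1
Reactants: 1 2-bromo-5-hydroxy-4-methoxybenzaldehyde
Product: 2 5-(benzyloxy)-2-bromo-4-methoxybenzaldehyde
Conditions: BnBr, K2CO3, DMF, 25 °C
Reagents that add atoms: benzyl bromide, BrCc1ccccc1
Why: Williamson O-benzylation of the phenoxide masks the ring A phenol, which would otherwise be triflated in step 4 and oxidised in step 7, and the ether falls in the final hydrogenolysis.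

Step 2
Reactants: 2 5-(benzyloxy)-2-bromo-4-methoxybenzaldehyde; 3 ethyl diazoacetate
Product: 4 ethyl 3-[5-(benzyloxy)-2-bromo-4-methoxyphenyl]-3-oxopropanoate
Conditions: NbCl5 (5 mol%), CH2Cl2, 25 °C
Reagents that add atoms: none
Why: Roskamp reaction, in which Lewis acid-promoted addition of the diazoester to the aldehyde and a 1,2-hydride shift with loss of N2 should give the β-ketoester that places the future C2 between the C1 ketone and the ester carbon; no stereocentre is formed.

Step 3
Reactants: 4 ethyl 3-[5-(benzyloxy)-2-bromo-4-methoxyphenyl]-3-oxopropanoate; 5 buta-1,3-diene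
Product: 6 ethyl (2S,3S)-7-(benzyloxy)-3-ethenyl-6-methoxy-1-oxo-1,2,3,4-tetrahydronaphthalene-2-carboxylate
Conditions: Pd(OAc)2 (5 mol%), (1,1'-binaphthalene-2,2'-diyl) N,N-bis(1-phenylethyl)phosphoramidite (12 mol%; the diastereomer with the axis unlike both phenylethyl centres, in whichever enantiomer leads to the 3S series), buta-1,3-diene (5 equiv), K2CO3, DMF, 80 °C, sealed tube
Reagents that add atoms: none
Why: Zerovalent palladium inserts into the C4a–Br bond of ring A, butadiene inserts so that the aryl carbon bonds to a terminal CH2 (C4–C4a), and the potassium enolate at C2 attacks the near terminus of the resulting π-allylpalladium (C2–C3) and releases the catalyst. The closest known reaction type is the Larock carboannulation of 1,3-dienes by aryl halides that carry a stabilised carbanion, run here with a chiral ligand as an asymmetric allylic alkylation. Ring B closes in a 6-exo allylic substitution, since attack at the far allyl terminus would need an eight-membered ring. The lasting stereocentre C3 is set by the ligand, which selects between π-allyl diastereomers that interconvert through the unsubstituted terminus (η3–η1–η3) faster than they are trapped, while the epimerisable C2 settles trans to the vinyl group. The step needs C- over O-allylation of the enolate (an O-allyl product would re-ionise, the C-product does not) and ring closure faster than β-hydride elimination to an aryl diene, which the tethered soft nucleophile secures. The fourth diene carbon stays as the vinyl CH2 and is removed in step 7.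

Step 4
Reactants: 6 ethyl (2S,3S)-7-(benzyloxy)-3-ethenyl-6-methoxy-1-oxo-1,2,3,4-tetrahydronaphthalene-2-carboxylate
Product: 7 ethyl (3S)-7-(benzyloxy)-3-ethenyl-6-methoxy-1-{[(trifluoromethyl)sulfonyl]oxy}-3,4-dihydronaphthalene-2-carboxylate
Conditions: NaH, PhNTf2, THF, 0 to 25 °C
Reagents that add atoms: N-phenylbis(trifluoromethanesulfonimide), O=S(=O)(N(c1ccccc1)S(=O)(=O)C(F)(F)F)C(F)(F)F
Why: O-sulfonylation of the sodium enolate of the β-ketoester should give the enol triflate, which fixes the C1=C2 double bond, deletes the labile C2 centre and leaves C3 untouched because C3–H is not acidic.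

Step 5
Reactants: 7 ethyl (3S)-7-(benzyloxy)-3-ethenyl-6-methoxy-1-{[(trifluoromethyl)sulfonyl]oxy}-3,4-dihydronaphthalene-2-carboxylate; 8 [4-(benzyloxy)-3-methoxyphenyl]boronic acid
Product: 9 ethyl (3S)-7-(benzyloxy)-1-[4-(benzyloxy)-3-methoxyphenyl]-3-ethenyl-6-methoxy-3,4-dihydronaphthalene-2-carboxylate
Conditions: Pd(PPh3)4 (5 mol%), K2CO3, dioxane/H2O, 80 °C
Reagents that add atoms: none
Why: Suzuki–Miyaura coupling of the electron-poor β-triflyloxy enoate should install the pendant aryl on C1 without touching the C3 stereocentre.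

Step 6
Reactants: 9 ethyl (3S)-7-(benzyloxy)-1-[4-(benzyloxy)-3-methoxyphenyl]-3-ethenyl-6-methoxy-3,4-dihydronaphthalene-2-carboxylate
Product: 10 [(3S)-7-(benzyloxy)-1-[4-(benzyloxy)-3-methoxyphenyl]-3-ethenyl-6-methoxy-3,4-dihydronaphthalen-2-yl]methanol
Conditions: DIBAL-H (i-Bu2AlH, 2.5 equiv), CH2Cl2, −78 to 0 °C; aq. KNaC4H4O6 work-up
Reagents that add atoms: none
Why: 1,2-Reduction of the conjugated ester by DIBAL-H should give the allylic alcohol (the C2 hydroxymethyl group) and spare both alkenes and the benzyl ethers.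

Step 7
Reactants: 10 [(3S)-7-(benzyloxy)-1-[4-(benzyloxy)-3-methoxyphenyl]-3-ethenyl-6-methoxy-3,4-dihydronaphthalen-2-yl]methanol
Product: 12 {(3R)-7-(benzyloxy)-1-[4-(benzyloxy)-3-methoxyphenyl]-6-methoxy-3,4-dihydronaphthalene-2,3-diyl}dimethanol, via lactol 11 (not isolated)
Conditions: OsO4 (2 mol%), NaIO4 (2.2 equiv), 2,6-lutidine, dioxane/H2O, 25 °C; aq. work-up; then NaBH4, MeOH, 0 °C
Reagents that add atoms: osmium tetroxide, O=[Os](=O)(=O)=O (catalytic oxygen carrier); sodium periodate, [Na+].[O-]I(=O)(=O)=O (terminal oxygen source)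
Why: Lemieux–Johnson cleavage, in which osmylation should be fastest at the unhindered vinyl group, the aldehyde is trapped at once by the allylic hydroxyl as lactol 11 (which shields C3 from enolisation), and borohydride reduces it to the C3 hydroxymethyl group with C3 unchanged in space (S becomes R by priority only).

Step 8
Reactants: 12 {(3R)-7-(benzyloxy)-1-[4-(benzyloxy)-3-methoxyphenyl]-6-methoxy-3,4-dihydronaphthalene-2,3-diyl}dimethanol
Product: 13 {(1R,2R,3R)-7-(benzyloxy)-1-[4-(benzyloxy)-3-methoxyphenyl]-6-methoxy-1,2,3,4-tetrahydronaphthalene-2,3-diyl}dimethanol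
Conditions: [Ir(cod)(PCy3)(py)]PF6 (10 mol%), H2 (20 bar), CH2Cl2, 25 °C
Reagents that add atoms: none
Why: Hydroxyl-directed homogeneous hydrogenation, in which the cationic iridium centre is held on the alkene face that carries the C3 hydroxymethyl group (chelation by this homoallylic hydroxyl, helped by the in-plane allylic one), so both hydrogens should be delivered syn to it, setting C1 (R) and C2 (R) with the aryl and the C2 hydroxymethyl cis to each other and trans to the C3 hydroxymethyl.

Step 9
Reactants: 13 {(1R,2R,3R)-7-(benzyloxy)-1-[4-(benzyloxy)-3-methoxyphenyl]-6-methoxy-1,2,3,4-tetrahydronaphthalene-2,3-diyl}dimethanol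
Product: 14 (6R,7R,8R)-8-(4-hydroxy-3-methoxyphenyl)-6,7-bis(hydroxymethyl)-3-methoxy-5,6,7,8-tetrahydronaphthalen-2-ol
Conditions: H2 (1 atm), Pd/C (10%), EtOAc/MeOH, 25 °C
Reagents that add atoms: none
Why: Hydrogenolysis of the two benzyl aryl ethers over palladium on carbon should free both phenols, while the stereocentres, the primary alcohols and the diarylmethine C–C bonds are inert.

**Compound list**

1 | 2-bromo-5-hydroxy-4-methoxybenzaldehyde | O=Cc1cc(O)c(OC)cc1Br | starting material
2 | 5-(benzyloxy)-2-bromo-4-methoxybenzaldehyde | O=Cc1cc(OCc2ccccc2)c(OC)cc1Br | intermediate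
3 | ethyl diazoacetate | CCOC(=O)C=[N+]=[N-] | starting material
4 | ethyl 3-[5-(benzyloxy)-2-bromo-4-methoxyphenyl]-3-oxopropanoate | CCOC(=O)CC(=O)c1cc(OCc2ccccc2)c(OC)cc1Br | intermediate
5 | buta-1,3-diene | C=CC=C | starting material
6 | ethyl (2S,3S)-7-(benzyloxy)-3-ethenyl-6-methoxy-1-oxo-1,2,3,4-tetrahydronaphthalene-2-carboxylate (trans; C2 epimerisable) | O=C1c2cc(OCc3ccccc3)c(OC)cc2C[C@@H](C=C)[C@@H]1C(=O)OCC | intermediate
7 | ethyl (3S)-7-(benzyloxy)-3-ethenyl-6-methoxy-1-{[(trifluoromethyl)sulfonyl]oxy}-3,4-dihydronaphthalene-2-carboxylate | CCOC(=O)C1=C(OS(=O)(=O)C(F)(F)F)c2cc(OCc3ccccc3)c(OC)cc2C[C@H]1C=C | intermediate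
8 | [4-(benzyloxy)-3-methoxyphenyl]boronic acid | OB(O)c1ccc(OCc2ccccc2)c(OC)c1 | starting material
9 | ethyl (3S)-7-(benzyloxy)-1-[4-(benzyloxy)-3-methoxyphenyl]-3-ethenyl-6-methoxy-3,4-dihydronaphthalene-2-carboxylate | CCOC(=O)C1=C(c2ccc(OCc3ccccc3)c(OC)c2)c2cc(OCc3ccccc3)c(OC)cc2C[C@H]1C=C | intermediate
10 | [(3S)-7-(benzyloxy)-1-[4-(benzyloxy)-3-methoxyphenyl]-3-ethenyl-6-methoxy-3,4-dihydronaphthalen-2-yl]methanol | OCC1=C(c2ccc(OCc3ccccc3)c(OC)c2)c2cc(OCc3ccccc3)c(OC)cc2C[C@H]1C=C | intermediate
11 | (3aR)-7-(benzyloxy)-9-[4-(benzyloxy)-3-methoxyphenyl]-6-methoxy-1,3,3a,4-tetrahydronaphtho[2,3-c]furan-3-ol (lactol, both anomers) | OC1OCC2=C(c3ccc(OCc4ccccc4)c(OC)c3)c3cc(OCc4ccccc4)c(OC)cc3C[C@@H]12 | intermediate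
12 | {(3R)-7-(benzyloxy)-1-[4-(benzyloxy)-3-methoxyphenyl]-6-methoxy-3,4-dihydronaphthalene-2,3-diyl}dimethanol | OCC1=C(c2ccc(OCc3ccccc3)c(OC)c2)c2cc(OCc3ccccc3)c(OC)cc2C[C@H]1CO | intermediate
13 | {(1R,2R,3R)-7-(benzyloxy)-1-[4-(benzyloxy)-3-methoxyphenyl]-6-methoxy-1,2,3,4-tetrahydronaphthalene-2,3-diyl}dimethanol | COc1cc([C@@H]2c3cc(OCc4ccccc4)c(OC)cc3C[C@@H](CO)[C@@H]2CO)ccc1OCc1ccccc1 | intermediate
14 | (6R,7R,8R)-8-(4-hydroxy-3-methoxyphenyl)-6,7-bis(hydroxymethyl)-3-methoxy-5,6,7,8-tetrahydronaphthalen-2-ol | COc1cc([C@@H]2c3cc(O)c(OC)cc3C[C@@H](CO)[C@@H]2CO)ccc1O | target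

**Step count and risks**

Total step count: 9. Longest linear sequence: 9 steps (1 to 14).

Steps most likely to fail:

1. Step 3 (key step). Oxidative addition into the electron-rich aryl bromide may be slow, the allylpalladium may undergo β-hydride elimination to an aryl diene before ring closure, or the enantioface selection may be weak. The fallback sets out from 2 and returns at 6, making the two bonds in separate known steps. Stille coupling of 2 with allyltributylstannane (Pd(PPh3)4, toluene, 100 °C) should give 5-(benzyloxy)-4-methoxy-2-(prop-2-en-1-yl)benzaldehyde F1. Cross-metathesis with (Z)-but-2-ene-1,4-diyl diacetate (second-generation Grubbs catalyst, CH2Cl2, 40 °C) should give (2E)-4-[4-(benzyloxy)-2-formyl-5-methoxyphenyl]but-2-en-1-yl acetate F2. Roskamp homologation with 3 (NbCl5, CH2Cl2) should give ethyl 3-{2-[(2E)-4-acetoxybut-2-en-1-yl]-5-(benzyloxy)-4-methoxyphenyl}-3-oxopropanoate F3. Intramolecular asymmetric Tsuji–Trost allylic alkylation (Pd2(dba)3, the enantiomer of trans-N,N'-bis[2-(diphenylphosphino)benzoyl]cyclohexane-1,2-diamine that delivers the (3S)-product, Et3N, CH2Cl2) should then close ring B at the internal allyl terminus to 6.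

2. Step 8. The tetrasubstituted, diaryl-substituted alkene may be reduced too slowly, the allylic alcohol may isomerise, or hydrogen may be delivered without control by the hydroxyl group.

3. Step 7. Osmylation may also attack the electron-rich tetrasubstituted styrenic alkene, or over-oxidation may occur. The fallback sets out from 7 and returns at 12, doing the cleavage before the cross-coupling, when the only other alkene is the electron-poor enol triflate. Treatment of 7 with OsO4/NaIO4/2,6-lutidine should give ethyl (3R)-7-(benzyloxy)-3-formyl-6-methoxy-1-{[(trifluoromethyl)sulfonyl]oxy}-3,4-dihydronaphthalene-2-carboxylate F4, reduced without isolation by NaBH4 to ethyl (3R)-7-(benzyloxy)-3-(hydroxymethyl)-6-methoxy-1-{[(trifluoromethyl)sulfonyl]oxy}-3,4-dihydronaphthalene-2-carboxylate F5. With catalytic TsOH this should lactonise to (3aR)-7-(benzyloxy)-6-methoxy-1-oxo-1,3,3a,4-tetrahydronaphtho[2,3-c]furan-9-yl trifluoromethanesulfonate F6. Suzuki–Miyaura coupling with 8 (Pd(PPh3)4, K2CO3, dioxane/H2O) should give (3aR)-7-(benzyloxy)-9-[4-(benzyloxy)-3-methoxyphenyl]-6-methoxy-3a,4-dihydronaphtho[2,3-c]furan-1(3H)-one F7, and DIBAL-H (excess, CH2Cl2, −78 to 0 °C) should reduce the lactone to 12.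

**Further compounds**

F1 | step 3 | 5-(benzyloxy)-4-methoxy-2-(prop-2-en-1-yl)benzaldehyde | O=Cc1cc(OCc2ccccc2)c(OC)cc1CC=C
F2 | step 3 | (2E)-4-[4-(benzyloxy)-2-formyl-5-methoxyphenyl]but-2-en-1-yl acetate | O=Cc1cc(OCc2ccccc2)c(OC)cc1C/C=C/COC(C)=O
F3 | step 3 | ethyl 3-{2-[(2E)-4-acetoxybut-2-en-1-yl]-5-(benzyloxy)-4-methoxyphenyl}-3-oxopropanoate | CCOC(=O)CC(=O)c1cc(OCc2ccccc2)c(OC)cc1C/C=C/COC(C)=O
F4 | step 7 | ethyl (3R)-7-(benzyloxy)-3-formyl-6-methoxy-1-{[(trifluoromethyl)sulfonyl]oxy}-3,4-dihydronaphthalene-2-carboxylate | CCOC(=O)C1=C(OS(=O)(=O)C(F)(F)F)c2cc(OCc3ccccc3)c(OC)cc2C[C@H]1C=O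
F5 | step 7 | ethyl (3R)-7-(benzyloxy)-3-(hydroxymethyl)-6-methoxy-1-{[(trifluoromethyl)sulfonyl]oxy}-3,4-dihydronaphthalene-2-carboxylate | CCOC(=O)C1=C(OS(=O)(=O)C(F)(F)F)c2cc(OCc3ccccc3)c(OC)cc2C[C@H]1CO
F6 | step 7 | (3aR)-7-(benzyloxy)-6-methoxy-1-oxo-1,3,3a,4-tetrahydronaphtho[2,3-c]furan-9-yl trifluoromethanesulfonate | O=C1OC[C@@H]2Cc3cc(OC)c(OCc4ccccc4)cc3C(OS(=O)(=O)C(F)(F)F)=C12
F7 | step 7 | (3aR)-7-(benzyloxy)-9-[4-(benzyloxy)-3-methoxyphenyl]-6-methoxy-3a,4-dihydronaphtho[2,3-c]furan-1(3H)-one | O=C1OC[C@@H]2Cc3cc(OC)c(OCc4ccccc4)cc3C(c3ccc(OCc4ccccc4)c(OC)c3)=C12
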